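**Retrosynthetic overview**
1. Target 11 ⇐ the two C2–O bonds: double catalyst-controlled oxygen transfer to the bis(3-silyloxybenzofuran) 8, each hemiketal stored as a silyl ketal and released by fluoride at the very end.
2. 8 ⇐ bis-coumaranone 7 by enol and phenol silylation.
3. 7 ⇐ both furanone rings closed by O-alkylation (O1–C2) of the biaryl bis(α-chloroketone) 6 ⇐ oxidative phenol dimerisation (C7–C7') of two molecules of chloroketone 5.
4. 5 ⇐ acylation of 4,5-dimethoxyresorcinol 3 with 2-chloropropanoic acid 4; 3 ⇐ Baeyer–Villiger oxidation of aldehyde 1.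
5. Ring order: arene (bought) → biaryl → two furanone rings → the two hemiketal centres last.

Assumption: the biaryl axis has no descriptor in the given structure and is left uncontrolled; the C2 hemiketal centres can epimerise by ring opening in base, so they are set in the last step and the product is handled only in neutral or weakly acidic media at or below room temperature.

**Step 1**
Reactants: 1 3-hydroxy-4,5-dimethoxybenzaldehyde
Product: 3 4,5-dimethoxybenzene-1,3-diol, via aryl formate 2 (not isolated)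
Conditions: mCPBA (1.3 equiv), CH2Cl2, 0 °C to rt; then MeOH, cat. HCl, rt, N2
Reagents that add atoms: mCPBA, OOC(=O)c1cccc(Cl)c1
Why: Baeyer–Villiger (Dakin-type) oxidation in which the electron-rich aryl group (para-OMe) migrates to give the formate, which acid methanolysis cleaves without exposing the air-sensitive resorcinol to base; no stereocentre.

**Step 2**
Reactants: 3 4,5-dimethoxybenzene-1,3-diol; 4 2-chloropropanoic acid (racemic)
Product: 5 2-chloro-1-(2,4-dihydroxy-5,6-dimethoxyphenyl)propan-1-one (racemic)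
Conditions: BF3·OEt2 (neat, 6 equiv), 70 °C, 3 h; aq. NaOAc work-up
Reagents that add atoms: 2-chloropropanoic acid (4), CC(Cl)C(=O)O
Why: BF3-mediated Friedel–Crafts (Nencki-type) acylation should go to the ring carbon ortho to one OH and para to the other, as 5-substituted resorcinols do, and BF3 does not cleave the methyl ethers; the CHCl centre is racemic and is destroyed later.

**Step 3**
Reactants: 5 2-chloro-1-(2,4-dihydroxy-5,6-dimethoxyphenyl)propan-1-one (two molecules, joined to each other)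
Product: 7 6,6'-dihydroxy-4,4',5,5'-tetramethoxy-2,2'-dimethyl-[7,7'-bi-1-benzofuran]-3,3'(2H,2'H)-dione (mixture of C2 epimers), via biaryl bis-chloroketone 6 (not isolated)
Conditions: FeCl3 (10 mol%), t-BuOOt-Bu (0.75 equiv per 5), HFIP, rt; evaporate; then NaOAc (5 equiv), EtOH, reflux, Ar
Reagents that add atoms: second molecule of 5, 2-chloro-1-(2,4-dihydroxy-5,6-dimethoxyphenyl)propan-1-one, CC(Cl)C(=O)c1c(O)cc(O)c(OC)c1OC
Why: Iron-catalysed oxidative phenol homocoupling joins two molecules of 5 at their single unsubstituted ring carbon (ortho to both hydroxyls, meta to the acyl group) with loss of one hydrogen from each, and acetate-mediated intramolecular Williamson etherification (5-exo-tet, the classical coumaranone synthesis) then closes both furanone rings through the hydroxyl ortho to each acyl group; the C2 centres formed here are uncontrolled and are erased in step 4.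

**Step 4**
Reactants: 7 6,6'-dihydroxy-4,4',5,5'-tetramethoxy-2,2'-dimethyl-[7,7'-bi-1-benzofuran]-3,3'(2H,2'H)-dione
Product: 8 3,3',6,6'-tetrakis(tert-butyldimethylsilyloxy)-4,4',5,5'-tetramethoxy-2,2'-dimethyl-7,7'-bi-1-benzofuran
Conditions: TBSOTf (5 equiv), Et3N (8 equiv), CH2Cl2, 0 °C to rt
Reagents that add atoms: TBSOTf, CC(C)(C)[Si](C)(C)OS(=O)(=O)C(F)(F)F
Why: Soft enolisation and O-silylation with a silyl triflate turns each coumaranone into an aromatic 3-silyloxybenzofuran (aromatisation favours O- over C-silylation) and caps both phenols, which erases the uncontrolled C2 centres and protects the phenols from the oxidant of step 5.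

**Step 5**
Reactants: 8 3,3',6,6'-tetrakis(tert-butyldimethylsilyloxy)-4,4',5,5'-tetramethoxy-2,2'-dimethyl-7,7'-bi-1-benzofuran
Product: 11 (2R,2'R)-2,2',6,6'-tetrahydroxy-4,4',5,5'-tetramethoxy-2,2'-dimethyl-[7,7'-bi-1-benzofuran]-3,3'(2H,2'H)-dione (target), via bis-epoxide 9 (not isolated), via tetrasilyl bis-ketal 10 (not isolated)
Conditions: chloro[(S,S)-N,N'-bis(3,5-di-tert-butylsalicylidene)cyclohexane-1,2-diaminato]manganese, MnCl(C36H52N2O2), trivalent manganese (10 mol%), 4-phenylpyridine N-oxide (40 mol%), PhIO (2.6 equiv), 4 Å MS, CH2Cl2, −20 °C; then Et3N·3HF (excess), THF, 0 °C to rt; pH 7 work-up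
Reagents that add atoms: iodosylbenzene, O=Ic1ccccc1
Why: Proposed new method: the pentavalent oxomanganese salen species formed from the chloromanganese complex and PhIO should transfer oxygen side-on to the electron-rich, cis-fused, aryl-conjugated C2=C3 bond of each 3-silyloxybenzofuran on the face fixed by the ligand, the 3-silyloxy epoxide then opens at the benzylic silyloxy-stabilised C3 and the silyl group shifts 1,4 onto the new oxygen without the C2–O bond ever breaking, so each C2 centre is set in the oxygen-transfer event and stored as a silyl ketal that cannot ring-open until Et3N·3HF releases the hemiketal under non-basic conditions; the (S,S) ligand is chosen because it gives (1S,2R)-indene oxide, which maps onto the face leading to (2R) here (the (R,R) complex is used if the sense proves opposite), and two independent transfers on the dimer raise the ee of the like product statistically; the closest known reactions are the salen-manganese epoxidation of indene and chromenes, the same catalysts on acyclic silyl enol ethers, and the Rubottom oxidation, none of which has been shown on a 3-silyloxybenzofuran or used to create a hemiketal centre.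

**Compound list**
1 | 3-hydroxy-4,5-dimethoxybenzaldehyde | O=Cc1cc(O)c(OC)c(OC)c1 | starting material
2 | 3-hydroxy-4,5-dimethoxyphenyl formate | O=COc1cc(O)c(OC)c(OC)c1 | intermediate
3 | 4,5-dimethoxybenzene-1,3-diol | Oc1cc(O)c(OC)c(OC)c1 | intermediate
4 | 2-chloropropanoic acid (racemic) | CC(Cl)C(=O)O | starting material
5 | 2-chloro-1-(2,4-dihydroxy-5,6-dimethoxyphenyl)propan-1-one (racemic) | CC(Cl)C(=O)c1c(O)cc(O)c(OC)c1OC | intermediate
6 | 1,1'-(2,2',6,6'-tetrahydroxy-4,4',5,5'-tetramethoxy-[1,1'-biphenyl]-3,3'-diyl)bis(2-chloropropan-1-one) (mixture of CHCl epimers) | CC(Cl)C(=O)c1c(O)c(-c2c(O)c(C(=O)C(C)Cl)c(OC)c(OC)c2O)c(O)c(OC)c1OC | intermediate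
7 | 6,6'-dihydroxy-4,4',5,5'-tetramethoxy-2,2'-dimethyl-[7,7'-bi-1-benzofuran]-3,3'(2H,2'H)-dione (mixture of C2 epimers) | CC1Oc2c(C1=O)c(OC)c(OC)c(O)c2-c1c(O)c(OC)c(OC)c2c1OC(C)C2=O | intermediate
8 | 3,3',6,6'-tetrakis(tert-butyldimethylsilyloxy)-4,4',5,5'-tetramethoxy-2,2'-dimethyl-7,7'-bi-1-benzofuran | Cc1oc2c(c1O[Si](C)(C)C(C)(C)C)c(OC)c(OC)c(O[Si](C)(C)C(C)(C)C)c2-c1c(O[Si](C)(C)C(C)(C)C)c(OC)c(OC)c2c(O[Si](C)(C)C(C)(C)C)c(C)oc12 | intermediate
9 | 7,7'-bi[(2S,3R)-3,6-bis(tert-butyldimethylsilyloxy)-2,3-epoxy-4,5-dimethoxy-2-methyl-2,3-dihydro-1-benzofuran] | C[C@@]12Oc3c(-c4c(O[Si](C)(C)C(C)(C)C)c(OC)c(OC)c5c4O[C@@]6(C)O[C@@]56O[Si](C)(C)C(C)(C)C)c(O[Si](C)(C)C(C)(C)C)c(OC)c(OC)c3[C@]1(O[Si](C)(C)C(C)(C)C)O2 | intermediate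
10 | (2S,2'S)-2,2',6,6'-tetrakis(tert-butyldimethylsilyloxy)-4,4',5,5'-tetramethoxy-2,2'-dimethyl-[7,7'-bi-1-benzofuran]-3,3'(2H,2'H)-dione (same spatial arrangement at C2 as the target; the descriptor changes only because OSi outranks the ring oxygen) | COc1c(O[Si](C)(C)C(C)(C)C)c(-c2c(O[Si](C)(C)C(C)(C)C)c(OC)c(OC)c3c2O[C@@](C)(O[Si](C)(C)C(C)(C)C)C3=O)c2c(c1OC)C(=O)[C@](C)(O[Si](C)(C)C(C)(C)C)O2 | intermediate
11 | (2R,2'R)-2,2',6,6'-tetrahydroxy-4,4',5,5'-tetramethoxy-2,2'-dimethyl-[7,7'-bi-1-benzofuran]-3,3'(2H,2'H)-dione | COc1c(O)c(-c2c(O)c(OC)c(OC)c3c2O[C@@](C)(O)C3=O)c2c(c1OC)C(=O)[C@](C)(O)O2 | target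

**Totals**
Total steps: 5. Longest linear sequence: 5 steps (from 1).

**Three steps most likely to fail**

Step 5 (the proposed new oxygen transfer). The risks are insufficient or reversed face selectivity on a tetrasubstituted heteroaromatic enol ether, competing oxidation of the electron-rich arene, and epimerisation when the hemiketal is released. The fallback uses known chemistry and sets out from 8. An ordinary Rubottom oxidation with dimethyldioxirane (acetone/CH2Cl2, −40 °C, no chiral catalyst) gives, after the same silyl shift, the three configurationally locked tetrasilyl bis-ketals in about 1:1:2 (the axis being left aside). These are 10, its enantiomer (2R,2'R)-2,2',6,6'-tetrakis(tert-butyldimethylsilyloxy)-4,4',5,5'-tetramethoxy-2,2'-dimethyl-[7,7'-bi-1-benzofuran]-3,3'(2H,2'H)-dione F1, and the unlike isomer (2R,2'S)-2,2',6,6'-tetrakis(tert-butyldimethylsilyloxy)-4,4',5,5'-tetramethoxy-2,2'-dimethyl-[7,7'-bi-1-benzofuran]-3,3'(2H,2'H)-dione F2. F2 is removed on silica, and 10 is separated from F1 by preparative chiral-phase SFC. The fallback comes back to the route at 10, which takes the fluoride stage of step 5.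

Step 3 (oxidative biaryl coupling). The risks are over-oxidation of the tetra-ortho-oxygenated biaryl, C–O coupling, iron chelation by the ortho-hydroxy ketone, and sluggish oxidation of a phenol para to a ketone. The fallback replaces oxidative coupling by halide cross-coupling and sets out from 5. N-Iodosuccinimide (MeCN, 0 °C) iodinates the only aromatic C–H to give 2-chloro-1-(2,4-dihydroxy-3-iodo-5,6-dimethoxyphenyl)propan-1-one F3. NaOAc in refluxing EtOH closes the ring to 6-hydroxy-7-iodo-4,5-dimethoxy-2-methyl-1-benzofuran-3(2H)-one F4. TBSOTf/Et3N gives 3,6-bis(tert-butyldimethylsilyloxy)-7-iodo-4,5-dimethoxy-2-methyl-1-benzofuran F5. Half of F5 is borylated (B2pin2, PdCl2(dppf), KOAc, dioxane, 80 °C) to 2-[3,6-bis(tert-butyldimethylsilyloxy)-4,5-dimethoxy-2-methyl-1-benzofuran-7-yl]-4,4,5,5-tetramethyl-1,3,2-dioxaborolane F6. Suzuki–Miyaura coupling of F6 with the remaining F5 (Pd(OAc)2, SPhos, anhydrous K3PO4, toluene, 90 °C) comes back to the route at 8.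

Step 2 (regiochemistry of the acylation). The risk is acylation between the two hydroxyls instead of between OH and OMe, or partial demethylation. The fallback reverses the order of the C–C bonds so that the biaryl occupies the competing position first; it sets out from 3. MOMCl/i-Pr2NEt gives 1,2-dimethoxy-3,5-bis(methoxymethoxy)benzene F7. n-BuLi (THF, 0 °C) metalates preferentially between the two OMOM groups to give [3,4-dimethoxy-2,6-bis(methoxymethoxy)phenyl]lithium F8. Anhydrous CuCl2 joins two molecules of it oxidatively to 3,3',4,4'-tetramethoxy-2,2',6,6'-tetrakis(methoxymethoxy)-1,1'-biphenyl F9. HCl/MeOH gives 3,3',4,4'-tetramethoxy-[1,1'-biphenyl]-2,2',6,6'-tetrol F10. Double acylation with 4 in BF3·OEt2 at the only free positions comes back to the route at 6, which takes the NaOAc stage of step 3.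

**Further compounds**
F1 | step 5 | (2R,2'R)-2,2',6,6'-tetrakis(tert-butyldimethylsilyloxy)-4,4',5,5'-tetramethoxy-2,2'-dimethyl-[7,7'-bi-1-benzofuran]-3,3'(2H,2'H)-dione | COc1c(O[Si](C)(C)C(C)(C)C)c(-c2c(O[Si](C)(C)C(C)(C)C)c(OC)c(OC)c3c2O[C@](C)(O[Si](C)(C)C(C)(C)C)C3=O)c2c(c1OC)C(=O)[C@@](C)(O[Si](C)(C)C(C)(C)C)O2
F2 | step 5 | (2R,2'S)-2,2',6,6'-tetrakis(tert-butyldimethylsilyloxy)-4,4',5,5'-tetramethoxy-2,2'-dimethyl-[7,7'-bi-1-benzofuran]-3,3'(2H,2'H)-dione | COc1c(O[Si](C)(C)C(C)(C)C)c(-c2c(O[Si](C)(C)C(C)(C)C)c(OC)c(OC)c3c2O[C@@](C)(O[Si](C)(C)C(C)(C)C)C3=O)c2c(c1OC)C(=O)[C@@](C)(O[Si](C)(C)C(C)(C)C)O2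
F3 | step 3 | 2-chloro-1-(2,4-dihydroxy-3-iodo-5,6-dimethoxyphenyl)propan-1-one (racemic) | CC(Cl)C(=O)c1c(O)c(I)c(O)c(OC)c1OC
F4 | step 3 | 6-hydroxy-7-iodo-4,5-dimethoxy-2-methyl-1-benzofuran-3(2H)-one (racemic) | CC1Oc2c(I)c(O)c(OC)c(OC)c2C1=O
F5 | step 3 | 3,6-bis(tert-butyldimethylsilyloxy)-7-iodo-4,5-dimethoxy-2-methyl-1-benzofuran | Cc1oc2c(I)c(O[Si](C)(C)C(C)(C)C)c(OC)c(OC)c2c1O[Si](C)(C)C(C)(C)C
F6 | step 3 | 2-[3,6-bis(tert-butyldimethylsilyloxy)-4,5-dimethoxy-2-methyl-1-benzofuran-7-yl]-4,4,5,5-tetramethyl-1,3,2-dioxaborolane | Cc1oc2c(B3OC(C)(C)C(C)(C)O3)c(O[Si](C)(C)C(C)(C)C)c(OC)c(OC)c2c1O[Si](C)(C)C(C)(C)C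
F7 | step 2 | 1,2-dimethoxy-3,5-bis(methoxymethoxy)benzene | COCOc1cc(OCOC)c(OC)c(OC)c1
F8 | step 2 | [3,4-dimethoxy-2,6-bis(methoxymethoxy)phenyl]lithium | [Li]c1c(OCOC)cc(OC)c(OC)c1OCOC
F9 | step 2 | 3,3',4,4'-tetramethoxy-2,2',6,6'-tetrakis(methoxymethoxy)-1,1'-biphenyl | COCOc1cc(OC)c(OC)c(OCOC)c1-c1c(OCOC)cc(OC)c(OC)c1OCOC
F10 | step 2 | 3,3',4,4'-tetramethoxy-[1,1'-biphenyl]-2,2',6,6'-tetrol | Oc1cc(OC)c(OC)c(O)c1-c1c(O)cc(OC)c(OC)c1O
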